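The runs are calculated for substances that don't exist; noise was put on by code.

If starting material and target leave a flask one for one, their difference stays put. The end of a flask can then be reckoned from this gap, c(target) − c(starting material), before its pace is known.

in all of them: enzyme 0.18 µM

| run | starting material | remark | time |
|---|---|---|---|
| grey | 0.022 M | the very flask that is asked about, followed so far |  |
| blue | 0.011 M | run made earlier |  |
| flask | 0.022 M |  | 30 h |

| run | time / h | target / % | starting material / % |
|---|---|---|---|
| grey | 0.200 | 56.7 | 39.5 |
| grey | 0.833 | 78.8 | 10.9 |
| grey | 3.00 | 67.9 | 8.1 |
| grey | 12.0 | 45.5 | 3.6 |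
| blue | 0.333 | 77.8 | 19.3 |
| blue | 1.33 | 82.6 | 10.5 |
| blue | 6.00 | 69.9 | 8.6 |
| blue | 30.0 | 53.1 | 1.2 |

(readings scatter by 0.3 percentage points)

- the earlier runs were read with a standard deviation of 0.3 percentage points

- the best time, 30 h at the latest, for target
- the amount of target, in percent of the starting material charged, at that time
- earliest time at which at least nineteen twentieths of that best amount are there
- latest time at which they still are

Take the conversion by itself first. In the blue run, starting material over target reads 0.123 at 6.00 h, and the grey run reads 0.119 at 3.00 h. These scattered readings from draining flasks are at most an estimate of the equilibrium ratio, and the blue one is carried forward here. On that estimate, with this step alone, target would stand at 89.0%, and the gap would stay at 0.781 of the charge.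

Now add the loss of both species. The reciprocal of the gap climbs above its value for that share of the charge. The climb reads 17.8 L mol⁻¹ at 3.00 h in grey, 31.9 L mol⁻¹ at 6.00 h in blue and 50.3 L mol⁻¹ at 12.0 h in grey. These points from two charges are taken here as one curve.

Then add the stop. At 30.0 h the blue ratio reads 0.0226, under the earlier 0.123, so the blue run no longer shows that ratio there. My reckoning takes the gap as frozen by then. The climb over the enzyme's working life, the lifetime climb, reads 58.7 L mol⁻¹ in blue. Both runs hold 0.18 µM of enzyme, so the same climb gives the grey flask a gap of 38.9% at 30 h.

The forecast puts the best time at 0.75 h with 79% target, and the window from 0.45 h to 1.45 h. It places the peak where “the remaining approach to equilibrium balances the drain”.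

The flask gives 0.762 h, 78.7%, 0.428 h and 1.65 h, so all four forecast values stand within tolerance. A run of this recipe peaking well away from 0.75 h would make the forecast wrong.

    starting material + enzyme ⇌ complex (K = 310 L mol⁻¹, k = 16000 L mol⁻¹ s⁻¹)
    complex ⇌ enzyme + target (K = 0.0250 M, k = 360 s⁻¹)
    starting material + target → side product (k = 0.00570 L mol⁻¹ s⁻¹)
    enzyme → spent catalyst (k = 1.20 × 10⁻⁴ s⁻¹)

After its peak the grey flask goes on changing: at 30.0 h it holds 38.7% target and 61.0% side product. Spent catalyst is 98.7% of the catalyst charged by 15.0 h. The flask's gap at 30.0 h is 38.3%, against the reckoned 38.9%. The neighbour flask charges 0.0088 M of starting material with the same enzyme, and the same lifetime climb gives it a gap of 55.6%. That neighbour reaches 84.8% target at best and ends with 57.4% target and 1.11% starting material, a gap of 56.3%.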